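**Retrosynthetic overview**

1. The acetyl group on C1 is traced back to a carboxylic acid (methyl ketone by MeLi addition), the acid to a methyl ester, with both phenols masked as MOM ethers for these operations.
2. The strategy rests on ring A (C1 acetyl, C2 OH, C3 H, C4 OH, C5 H, C6 carrying the chain C1'–C10' that ends in phenyl ring B): it has the oxidation pattern of a cyclohexane-1,3-dione with carbonyls at C2 and C4, the chain on C6 and a carboxyl carbon on C1, so the resorcinol is made by dehydrogenating that saturated ring.
3. The dione ester is cut at C1–C6 (Michael addition) and C2–C3 (Claisen condensation) into dimethyl malonate and (E)-14-phenyltetradec-3-en-2-one.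
4. The enone comes from 11-phenylundecanal and the acetonyl ylide; the aldehyde comes from undec-10-en-1-ol and bromobenzene by hydroboration, B-alkyl Suzuki–Miyaura coupling and oxidation.
5. Ring order: ring B is bought as bromobenzene; ring A is the only ring built, closed in step 4 and aromatised in step 5.

Key step: step 4

Assumption: in step 1 the hydroboration of the terminal alkene of 1 is taken to outrun reaction of 9-BBN at the free hydroxyl (excess 9-BBN is used and any O–B bond is cleaved by the aqueous NaOH of the coupling); dione ester 11 is drawn in its diketo form although it should exist largely as enol tautomers.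

**Route**

Step 1
Reactants: 1 undec-10-en-1-ol; 2 bromobenzene
Product: 4 11-phenylundecan-1-ol, via B-alkyl borane 3 (not isolated)
Conditions: 9-BBN (2 equiv), THF, 0 °C → rt; then 2, Pd(dppf)Cl2 (3 mol %), 3 M aq NaOH, THF, 65 °C
Reagents that add atoms: none
Why: Anti-Markovnikov hydroboration of the terminal alkene gives the primary B-alkyl-9-BBN 3, which should couple with bromobenzene in a B-alkyl Suzuki–Miyaura reaction, the dppf ligand favouring reductive elimination over β-hydride elimination.

Step 2
Reactants: 4 11-phenylundecan-1-ol
Product: 5 11-phenylundecanal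
Conditions: TEMPO (10 mol %), PhI(OAc)2 (1.1 equiv), CH2Cl2, rt
Reagents that add atoms: none
Why: TEMPO-catalysed oxoammonium oxidation with PhI(OAc)2 as terminal oxidant should stop at the aldehyde for a primary aliphatic alcohol and leave the benzylic CH2 untouched.

Step 3
Reactants: 5 11-phenylundecanal; 6 1-(triphenylphosphoranylidene)propan-2-one
Product: 7 (E)-14-phenyltetradec-3-en-2-one
Conditions: 6 (1.3 equiv), toluene, 90 °C
Reagents that add atoms: none
Why: Wittig olefination with a carbonyl-stabilised ylide is reversible up to the oxaphosphetane and should therefore give the (E)-enone selectively.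

Step 4
Reactants: 7 (E)-14-phenyltetradec-3-en-2-one; 8 dimethyl malonate
Product: 11 methyl 2,4-dioxo-6-(10-phenyldecyl)cyclohexane-1-carboxylate (racemic trans), via Michael adduct 9 (not isolated), via sodium enolate 10 (not isolated)
Conditions: NaOMe (1.2 equiv), 8 (1.2 equiv), MeOH, reflux; then 1 M aq HCl, 0 °C
Reagents that add atoms: none
Why: Methoxide converts dimethyl malonate into its anion, which adds 1,4 to enone 7 and forms bond C1–C6; proton transfer in adduct 9 then gives the methyl-ketone enolate, whose terminal carbon attacks one ester carbonyl and expels methoxide, forming bond C2–C3. The closest known reaction type is the Michael–Claisen annulation of malonates with alk-3-en-2-ones, which delivers 5-alkylcyclohexane-1,3-dione-4-carboxylates on the way to 5-alkylresorcinols. Ring A closes by a 6-(enolexo)-exo-trig acyl substitution, and the closure is pulled forward because the product is deprotonated at once to the vinylogous carboxylate 10, which only the acid work-up releases as 11. C6 is created without control in the Michael step (racemic), and C1, an epimerisable β-keto ester carbon, should settle trans to the chain under the equilibrating conditions; neither centre matters because both become sp2 in step 5. The step needs regiocontrol, with the ester-bearing carbon next to the chain-bearing carbon, and this is fixed by polarity, since the malonate carbon can bond only to the β-carbon of 7, which carries the chain. It also needs Claisen closure to win over aldol closure, which is secured because the only electrophiles within reach of the ketone enolate are ester carbonyls.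

Step 5
Reactants: 11 methyl 2,4-dioxo-6-(10-phenyldecyl)cyclohexane-1-carboxylate
Product: 13 methyl 2,4-dihydroxy-6-(10-phenyldecyl)benzoate, via bromo dione 12 (not isolated)
Conditions: Br2 (1.05 equiv), DMF, 0 °C → rt, then 80 °C
Reagents that add atoms: none
Why: α-Bromination of the enolised 1,3-dione followed by thermal loss of HBr and tautomerisation (halogenation–dehydrohalogenation aromatisation of cyclohexane-1,3-diones) should give the resorcinol ester, erasing both stereocentres of 11, while ring B, an unactivated alkylbenzene, does not react with Br2 in DMF without a Lewis acid.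

Step 6
Reactants: 13 methyl 2,4-dihydroxy-6-(10-phenyldecyl)benzoate
Product: 15 methyl 2,4-bis(methoxymethoxy)-6-(10-phenyldecyl)benzoate, via disodium bis-phenoxide 14 (not isolated)
Conditions: NaH (2.5 equiv), DMF, 0 °C; then MOMCl (2.6 equiv), 0 °C → rt
Reagents that add atoms: chloromethyl methyl ether, COCCl
Why: Williamson-type O-alkylation of the bis-phenoxide 14 with MOMCl should protect both hydroxyls, NaH being chosen because the C2 hydroxyl is hydrogen-bonded to the ester carbonyl and is alkylated only sluggishly with amine bases.

Step 7
Reactants: 15 methyl 2,4-bis(methoxymethoxy)-6-(10-phenyldecyl)benzoate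
Product: 17 2,4-bis(methoxymethoxy)-6-(10-phenyldecyl)benzoic acid, via potassium carboxylate 16 (not isolated)
Conditions: KOH (10 equiv), DMSO/H2O 4:1, 90 °C; then 1 M aq HCl to pH 4, 0 °C
Reagents that add atoms: potassium hydroxide, [K+].[OH-]
Why: Saponification of the di-ortho-substituted ester by poorly solvated hydroxide in wet DMSO should proceed because nothing else in 15 is base-sensitive (MOM ethers are stable to base), and the cold acidification to pH 4 only should spare the acetals.

Step 8
Reactants: 17 2,4-bis(methoxymethoxy)-6-(10-phenyldecyl)benzoic acid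
Product: 20 1-[2,4-bis(methoxymethoxy)-6-(10-phenyldecyl)phenyl]ethan-1-one, via lithium carboxylate 18 (not isolated), via dilithium gem-diolate 19 (not isolated)
Conditions: MeLi (3.5 equiv), THF, 0 °C → rt; inverse quench into ice-water
Reagents that add atoms: methyllithium, [Li]C
Why: Addition of methyllithium to the lithium carboxylate (ketone synthesis from a carboxylic acid and an organolithium) gives the dilithium gem-diolate 19, which does not collapse before the aqueous quench, so the ketone should not meet MeLi, and the two ortho substituents further disfavour a second addition.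

Step 9
Reactants: 20 1-[2,4-bis(methoxymethoxy)-6-(10-phenyldecyl)phenyl]ethan-1-one
Product: 21 1-[2,4-dihydroxy-6-(10-phenyldecyl)phenyl]ethan-1-one (CNP0380873.0)
Conditions: HCl (3 M aq, cat.), MeOH, 50 °C
Reagents that add atoms: none
Why: Acid-catalysed acetal exchange with methanol should cleave both MOM ethers as dimethoxymethane and leave the hydrogen-bonded 2-hydroxyacetophenone, which is stable to dilute acid.

**Compound list**

1 | undec-10-en-1-ol | C=CCCCCCCCCCO | starting material
2 | bromobenzene | Brc1ccccc1 | starting material
3 | 11-(9-borabicyclo[3.3.1]nonan-9-yl)undecan-1-ol | OCCCCCCCCCCCB1C2CCCC1CCC2 | intermediate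
4 | 11-phenylundecan-1-ol | OCCCCCCCCCCCc1ccccc1 | intermediate
5 | 11-phenylundecanal | O=CCCCCCCCCCCc1ccccc1 | intermediate
6 | 1-(triphenylphosphoranylidene)propan-2-one | CC(=O)C=P(c1ccccc1)(c1ccccc1)c1ccccc1 | starting material
7 | (E)-14-phenyltetradec-3-en-2-one | CC(=O)/C=C/CCCCCCCCCCc1ccccc1 | intermediate
8 | dimethyl malonate | COC(=O)CC(=O)OC | starting material
9 | dimethyl 2-(2-oxo-14-phenyltetradecan-4-yl)propanedioate (racemic, one enantiomer drawn) | COC(=O)C(C(=O)OC)[C@H](CC(C)=O)CCCCCCCCCCc1ccccc1 | intermediate
10 | sodium 4-(methoxycarbonyl)-3-oxo-5-(10-phenyldecyl)cyclohex-1-en-1-olate (racemic trans, one enantiomer drawn) | [Na+].COC(=O)[C@H]1C(=O)C=C([O-])C[C@@H]1CCCCCCCCCCc1ccccc1 | intermediate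
11 | methyl 2,4-dioxo-6-(10-phenyldecyl)cyclohexane-1-carboxylate (racemic trans, one enantiomer drawn) | COC(=O)[C@H]1C(=O)CC(=O)C[C@@H]1CCCCCCCCCCc1ccccc1 | intermediate
12 | methyl 3-bromo-2,4-dioxo-6-(10-phenyldecyl)cyclohexane-1-carboxylate (racemic, C3 undefined) | COC(=O)[C@H]1C(=O)C(Br)C(=O)C[C@@H]1CCCCCCCCCCc1ccccc1 | intermediate
13 | methyl 2,4-dihydroxy-6-(10-phenyldecyl)benzoate | COC(=O)c1c(O)cc(O)cc1CCCCCCCCCCc1ccccc1 | intermediate
14 | disodium 4-(methoxycarbonyl)-5-(10-phenyldecyl)benzene-1,3-bis(olate) | [Na+].[Na+].COC(=O)c1c([O-])cc([O-])cc1CCCCCCCCCCc1ccccc1 | intermediate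
15 | methyl 2,4-bis(methoxymethoxy)-6-(10-phenyldecyl)benzoate | COC(=O)c1c(OCOC)cc(OCOC)cc1CCCCCCCCCCc1ccccc1 | intermediate
16 | potassium 2,4-bis(methoxymethoxy)-6-(10-phenyldecyl)benzoate | [K+].[O-]C(=O)c1c(OCOC)cc(OCOC)cc1CCCCCCCCCCc1ccccc1 | intermediate
17 | 2,4-bis(methoxymethoxy)-6-(10-phenyldecyl)benzoic acid | OC(=O)c1c(OCOC)cc(OCOC)cc1CCCCCCCCCCc1ccccc1 | intermediate
18 | lithium 2,4-bis(methoxymethoxy)-6-(10-phenyldecyl)benzoate | [Li+].[O-]C(=O)c1c(OCOC)cc(OCOC)cc1CCCCCCCCCCc1ccccc1 | intermediate
19 | dilithium 1-[2,4-bis(methoxymethoxy)-6-(10-phenyldecyl)phenyl]ethane-1,1-bis(olate) | [Li+].[Li+].CC([O-])([O-])c1c(OCOC)cc(OCOC)cc1CCCCCCCCCCc1ccccc1 | intermediate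
20 | 1-[2,4-bis(methoxymethoxy)-6-(10-phenyldecyl)phenyl]ethan-1-one | CC(=O)c1c(OCOC)cc(OCOC)cc1CCCCCCCCCCc1ccccc1 | intermediate
21 | 1-[2,4-dihydroxy-6-(10-phenyldecyl)phenyl]ethan-1-one | CC(=O)c1c(O)cc(O)cc1CCCCCCCCCCc1ccccc1 | target

**Step count**

Total step count: 9. Longest linear sequence: 9 steps (1 → 21).

**Steps most likely to fail and their fallbacks**

Step 4. At reflux the conjugate addition may revert, or adventitious hydroxide may cleave and decarboxylate the β-keto ester before or after ring closure, so the C1 ester is lost or the ring does not close. The fallback builds the same adduct with a different bond order and sets out from aldehyde 5 and malonate 8. Knoevenagel condensation (TiCl4, pyridine, THF, 0 °C → rt) should give dimethyl 2-(11-phenylundecylidene)propanedioate F1. Mukaiyama–Michael addition of 2-(trimethylsilyloxy)prop-1-ene to F1 (TiCl4, CH2Cl2, −78 °C, aqueous work-up) should then give adduct 9, now isolated. Closing 9 under aprotic conditions (KOtBu, 2.2 equiv, THF, 0 °C → rt, then 1 M aq HCl) rejoins the route at 11.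

Step 5. The resorcinol ring is more reactive towards bromine than the dione from which it forms, so ring bromination may compete as soon as the arene appears; on heating, bromide may also demethylate and decarboxylate the β-keto ester. The fallback sets out from 11 and over-brominates on purpose. Br2 (3.1 equiv) in AcOH at rt should give methyl 3,5-dibromo-2,4-dihydroxy-6-(10-phenyldecyl)benzoate F2. Hydrogenolysis of both C–Br bonds (H2, Pd/C, NaOAc, MeOH, rt) then returns to the route at 13; any stray bromine on ring B would be removed in the same operation.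

Step 8. The ketone may be released while MeLi is still present and add a second methyl group, or addition to the crowded lithium carboxylate may stall. The fallback sets out from ester 15 (and so also bypasses the slow saponification of step 7). LiAlH4 (THF, 0 °C) should give [2,4-bis(methoxymethoxy)-6-(10-phenyldecyl)phenyl]methanol F3. MnO2 (CH2Cl2, rt) should give 2,4-bis(methoxymethoxy)-6-(10-phenyldecyl)benzaldehyde F4. MeMgBr (THF, 0 °C) should give racemic 1-[2,4-bis(methoxymethoxy)-6-(10-phenyldecyl)phenyl]ethan-1-ol F5. Oxidation with Dess–Martin periodinane (NaHCO3, CH2Cl2, rt) rejoins the route at 20.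

**Further compounds**

F1 | step 4 | dimethyl 2-(11-phenylundecylidene)propanedioate | COC(=O)C(=CCCCCCCCCCCc1ccccc1)C(=O)OC
F2 | step 5 | methyl 3,5-dibromo-2,4-dihydroxy-6-(10-phenyldecyl)benzoate | COC(=O)c1c(O)c(Br)c(O)c(Br)c1CCCCCCCCCCc1ccccc1
F3 | step 8 | [2,4-bis(methoxymethoxy)-6-(10-phenyldecyl)phenyl]methanol | OCc1c(OCOC)cc(OCOC)cc1CCCCCCCCCCc1ccccc1
F4 | step 8 | 2,4-bis(methoxymethoxy)-6-(10-phenyldecyl)benzaldehyde | O=Cc1c(OCOC)cc(OCOC)cc1CCCCCCCCCCc1ccccc1
F5 | step 8 | 1-[2,4-bis(methoxymethoxy)-6-(10-phenyldecyl)phenyl]ethan-1-ol (racemic) | CC(O)c1c(OCOC)cc(OCOC)cc1CCCCCCCCCCc1ccccc1
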